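A direct plan would prenylate 4-bromo-3-hydroxybenzaldehyde, extend it through an arylidene hydantoin to the arylpyruvic acid A1, and condense A1 with (4-hydroxyphenyl)acetic acid in Ac2O to the maleic anhydride A2.
Hydrogenation of A2 would give the cis-anhydride A3; methanolysis of A3 at one carbonyl and deacetylation would give the target.
Weakest would be the site-selective methanolysis of A3: two similar carbonyls beside an epimerisable α-aryl centre, without precedent, on the last material.
Next would be the enantioselective hydrogenation of the tetrasubstituted alkene of A2, which stakes both stereocentres on one untested catalyst match.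
Third would be the hydantoin detour to A1: three operations (hot NaOH on an o-prenylphenol, a labile α-keto acid) for one carbon and no stereochemistry.

**Plan of the new route**
Cuts, in retrosynthetic order: the aryl–prenyl bond; the C1 carboxyl, written back as an (E)-propenyl group; then the C2–C3 bond, by a retro-Ireland–Claisen step to a 3-arylpropanoate of an (R,E)-4-arylbut-3-en-2-ol.
Enabling feature: the array C4(=O)–C3–C2–C1, two adjacent CH stereocentres between two carboxyl carbons, is a γ,δ-unsaturated acid once C1 is an alkene carbon.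
No ring is formed at any stage; both benzene rings are bought and the only cyclic array is the chair transition state of the key step.
The carboxyls differ from birth (C4 is the Claisen acid, esterified at once; C1 stays an alkene until cleaved to the free acid), so no anhydride is opened.
Both stereocentres descend from one CBS-set carbinol, so no tetrasubstituted alkene is hydrogenated, and no α-keto acid is made.

Key step: step 6

Assumption: the (S)-oxazaborolidine is taken to give the R carbinol of 10, the alkenyl group acting as the large substituent as an aryl group does in aryl methyl ketones; if the sense were reversed, the other catalyst enantiomer would be used.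
Abbreviations: TBS = tert-butyldimethylsilyl; TBSO = (tert-butyldimethylsilyl)oxy; target numbering is C1 (CO2H), C2 (aryl), C3 (benzyl), C4 (CO2Me).

Step 1
Reactants: 1 4-bromo-3-hydroxybenzaldehyde; 2 2,2-dimethyl-1,3-dioxane-4,6-dione (Meldrum's acid)
Product: 5 3-(4-bromo-3-hydroxyphenyl)propanoic acid, via arylidene Meldrum's acid 3 (not isolated), via benzyl Meldrum's acid 4 (not isolated)
Conditions: 2 (1.05 eq), HCO2H/Et3N (5:2, 5 eq HCO2H), neat, 95 °C, 4 h; then 2 M HCl, EtOAc
Reagents that add atoms: none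
Why: Reductive Knoevenagel sequence (condensation, hydride transfer from formate to the arylidene malonate, then hydrolysis and decarboxylation of the dioxanedione ring by the water set free in the condensation) should give the saturated acid directly, under metal-free conditions that leave the aryl bromide and the phenol untouched.

Step 2
Reactants: 5 3-(4-bromo-3-hydroxyphenyl)propanoic acid
Product: 7 3-[4-bromo-3-(TBSO)phenyl]propanoic acid, via bis-silyl compound 6 (not isolated)
Conditions: TBSCl (2.4 eq), imidazole (5 eq), DMF, rt, 12 h; then THF/H2O/AcOH (4:1:1), rt, 2 h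
Reagents that add atoms: tert-butyl(chloro)dimethylsilane, CC(C)(C)[Si](C)(C)Cl
Why: Exhaustive silylation followed by selective hydrolysis of the far more labile silyl ester should leave only the phenol protected, as an aryl silyl ether that tolerates amide base, ozone and chlorite and is removed by fluoride at the end.

Step 3
Reactants: 8 (3E)-4-(4-hydroxyphenyl)but-3-en-2-one
Product: 9 (3E)-4-[4-(TBSO)phenyl]but-3-en-2-one
Conditions: TBSCl (1.2 eq), imidazole (2.2 eq), CH2Cl2, rt, 3 h
Reagents that add atoms: tert-butyl(chloro)dimethylsilane, CC(C)(C)[Si](C)(C)Cl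
Why: Silyl ether formation on the phenol masks the only acidic proton of the enone before the borane reduction and the later enolate chemistry.

Step 4
Reactants: 9 (3E)-4-[4-(TBSO)phenyl]but-3-en-2-one
Product: 10 (2R,3E)-4-[4-(TBSO)phenyl]but-3-en-2-ol
Conditions: (S)-2-methyl-CBS-oxazaborolidine [(S)-1-methyl-3,3-diphenyltetrahydro-1H,3H-pyrrolo[1,2-c][1,3,2]oxazaborole] (15 mol%), BH3·SMe2 (0.7 eq), THF, −20 °C, 9 added over 1 h; MeOH quench
Reagents that add atoms: none
Why: Corey–Bakshi–Shibata reduction, in which the ketone binds the ring boron with the styrenyl group as the large substituent and hydride is delivered intramolecularly to one carbonyl face, should set the R carbinol, 1,2-reduction outrunning hydroboration of the conjugated alkene at −20 °C.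

Step 5
Reactants: 7 3-[4-bromo-3-(TBSO)phenyl]propanoic acid; 10 (2R,3E)-4-[4-(TBSO)phenyl]but-3-en-2-ol
Product: 11 (2R,3E)-4-[4-(TBSO)phenyl]but-3-en-2-yl 3-[4-bromo-3-(TBSO)phenyl]propanoate
Conditions: DCC (N,N'-dicyclohexylcarbodiimide, 1.2 eq), DMAP (0.1 eq), CH2Cl2, 0 °C → rt, 6 h; filtration, Et3N-deactivated silica
Reagents that add atoms: none
Why: Steglich esterification under nucleophilic catalysis should acylate the secondary allylic alcohol without ionising the electron-rich cinnamyl-type C–O bond, so that the carbinol configuration and the alkene geometry are preserved.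

Step 6
Reactants: 11 (2R,3E)-4-[4-(TBSO)phenyl]but-3-en-2-yl 3-[4-bromo-3-(TBSO)phenyl]propanoate
Product: 14 (2S,3S,4E)-2-{[4-bromo-3-(TBSO)phenyl]methyl}-3-[4-(TBSO)phenyl]hex-4-enoic acid, via (E)-silyl ketene acetal 12 (not isolated), via trimethylsilyl ester 13 (not isolated)
Conditions: LiN(iPr)2 (LDA, 1.2 eq), THF, −78 °C, 30 min; TMSCl/Et3N (1:1, 1.6 eq), −78 °C → rt, then 50 °C, 3 h; 5% aq. citric acid/THF, rt, 30 min
Reagents that add atoms: none
Why: Ireland–Claisen rearrangement: LiN(iPr)2 in THF without polar cosolvent should give the kinetic E(O) lithium enolate, TMSCl traps it as the (E)-silyl ketene acetal 12 (CH2Ar cis to the allylic oxygen), and 12 undergoes a concerted suprafacial [3,3]-sigmatropic shift on warming, the carbinol C–O bond breaking as the C–C bond between the two future stereocentres forms; the silicon of TMSCl is carried only in 12 and 13 and leaves as trimethylsilanol on work-up. The closest known reaction type is the ester enolate Claisen rearrangement of (E)-cinnamyl and (E)-crotyl alkanoates of secondary allylic alcohols. No ring is closed; the only cyclic array is the six-membered chair transition state. The aryl-bearing centre (C3 of 14, C2 of the target) is controlled by the R carbinol: with its methyl group equatorial in the chair, bond formation is forced onto one face of the (E)-alkene, which should give S and the (E)-propenyl group while the carbinol centre is consumed. The benzyl-bearing centre (C2 of 14, C3 of the target) is controlled by the ketene acetal geometry: the E(O) geometry places the benzyl group axial in the same chair and so should give the anti (2S,3S) pair. The step needs E(O) over Z(O) enolisation (kinetic deprotonation in THF alone), chair over boat (acyclic system) and complete chirality transfer (disubstituted (E)-alkene beside a secondary carbinol), and at −78 °C the aryl bromide and both aryl silyl ethers should be inert to the amide base.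

Step 7
Reactants: 14 (2S,3S,4E)-2-{[4-bromo-3-(TBSO)phenyl]methyl}-3-[4-(TBSO)phenyl]hex-4-enoic acid
Product: 15 methyl (2S,3S,4E)-2-{[4-bromo-3-(TBSO)phenyl]methyl}-3-[4-(TBSO)phenyl]hex-4-enoate
Conditions: TMSCHN2 (2 M in hexane, 1.5 eq), toluene/MeOH (4:1), 0 °C → rt, 30 min; AcOH quench; chromatography (removal of any syn isomer)
Reagents that add atoms: (trimethylsilyl)diazomethane, C[Si](C)(C)C=[N+]=[N-]
Why: O-Methylation of the acid by diazomethane released in situ from TMSCHN2 and methanol (proton transfer, then SN2 on the methyldiazonium ion) touches neither stereocentre and turns the Claisen-derived carboxyl (C4 of the target) into the methyl ester while C1 is still an alkene.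

Step 8
Reactants: 15 methyl (2S,3S,4E)-2-{[4-bromo-3-(TBSO)phenyl]methyl}-3-[4-(TBSO)phenyl]hex-4-enoate
Product: 18 (2S,3S)-3-{[4-bromo-3-(TBSO)phenyl]methyl}-2-[4-(TBSO)phenyl]-4-methoxy-4-oxobutanoic acid, via secondary ozonide 16 (not isolated), via aldehyde 17 (not isolated)
Conditions: O3/O2, CH2Cl2, −78 °C (Sudan Red 7B end point), N2 purge; PPh3 (1.3 eq), −78 °C → rt; evaporate; NaClO2 (3 eq), NaH2PO4 (4 eq), 2-methylbut-2-ene (10 eq), t-BuOH/H2O (4:1), 0 °C, 2 h
Reagents that add atoms: ozone, [O-][O+]=O; sodium chlorite, [Na+].[O-]Cl=O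
Why: Ozonolysis of the only alkene (cycloaddition, cycloreversion and recombination to the secondary ozonide, reduced by PPh3) followed at once by Pinnick oxidation should turn the propenyl group into the free C1 carboxyl under non-basic conditions that spare the α-aryl stereocentre, the methyl ester, the aryl bromide and the silyl ethers.

Step 9
Reactants: 18 (2S,3S)-3-{[4-bromo-3-(TBSO)phenyl]methyl}-2-[4-(TBSO)phenyl]-4-methoxy-4-oxobutanoic acid; 19 tributyl(3-methylbut-2-en-1-yl)stannane
Product: 20 (2S,3S)-2-[4-(TBSO)phenyl]-3-{[3-(TBSO)-4-(3-methylbut-2-en-1-yl)phenyl]methyl}-4-methoxy-4-oxobutanoic acid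
Conditions: 19 (2.0 eq), Pd(PPh3)4 (5 mol%), iPr2NEt (1.2 eq), degassed DMF, 85 °C, 12 h; pH 4 phosphate buffer, EtOAc; short silica plug
Reagents that add atoms: none
Why: Stille coupling (oxidative addition of zerovalent palladium into the C–Br bond, transmetalation of the allylic stannane, reductive elimination at the unhindered CH2 terminus) should give the linear prenyl arene under neutral conditions in which the carboxylate, the ester and both stereocentres are inert, the amine keeping the acid from protonating the stannane.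

Step 10
Reactants: 20 (2S,3S)-2-[4-(TBSO)phenyl]-3-{[3-(TBSO)-4-(3-methylbut-2-en-1-yl)phenyl]methyl}-4-methoxy-4-oxobutanoic acid
Product: 21 (2S,3S)-2-(4-hydroxyphenyl)-3-{[3-hydroxy-4-(3-methylbut-2-en-1-yl)phenyl]methyl}-4-methoxy-4-oxobutanoic acid (target)
Conditions: Bu4NF (TBAF, 1 M in THF, 3 eq), AcOH (3.5 eq), THF, 0 °C → rt, 1 h; pH 4 phosphate buffer, EtOAc
Reagents that add atoms: none
Why: Fluoride-induced cleavage of the two aryl silyl ethers, buffered with acetic acid so that neither a phenoxide nor an ester enolate persists, should release the target without touching the methyl ester, the stereocentres or the acid-sensitive o-prenylphenol.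

**Compound list**
1 | 4-bromo-3-hydroxybenzaldehyde | O=Cc1ccc(Br)c(O)c1 | starting material
2 | 2,2-dimethyl-1,3-dioxane-4,6-dione (Meldrum's acid) | CC1(C)OC(=O)CC(=O)O1 | starting material
3 | 5-[(4-bromo-3-hydroxyphenyl)methylidene]-2,2-dimethyl-1,3-dioxane-4,6-dione | CC1(C)OC(=O)C(=Cc2ccc(Br)c(O)c2)C(=O)O1 | intermediate
4 | 5-[(4-bromo-3-hydroxyphenyl)methyl]-2,2-dimethyl-1,3-dioxane-4,6-dione | CC1(C)OC(=O)C(Cc2ccc(Br)c(O)c2)C(=O)O1 | intermediate
5 | 3-(4-bromo-3-hydroxyphenyl)propanoic acid | OC(=O)CCc1ccc(Br)c(O)c1 | intermediate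
6 | tert-butyldimethylsilyl 3-{4-bromo-3-[(tert-butyldimethylsilyl)oxy]phenyl}propanoate | CC(C)(C)[Si](C)(C)OC(=O)CCc1ccc(Br)c(O[Si](C)(C)C(C)(C)C)c1 | intermediate
7 | 3-{4-bromo-3-[(tert-butyldimethylsilyl)oxy]phenyl}propanoic acid | OC(=O)CCc1ccc(Br)c(O[Si](C)(C)C(C)(C)C)c1 | intermediate
8 | (3E)-4-(4-hydroxyphenyl)but-3-en-2-one | CC(=O)/C=C/c1ccc(O)cc1 | starting material
9 | (3E)-4-{4-[(tert-butyldimethylsilyl)oxy]phenyl}but-3-en-2-one | CC(=O)/C=C/c1ccc(O[Si](C)(C)C(C)(C)C)cc1 | intermediate
10 | (2R,3E)-4-{4-[(tert-butyldimethylsilyl)oxy]phenyl}but-3-en-2-ol | C[C@@H](O)/C=C/c1ccc(O[Si](C)(C)C(C)(C)C)cc1 | intermediate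
11 | (2R,3E)-4-{4-[(tert-butyldimethylsilyl)oxy]phenyl}but-3-en-2-yl 3-{4-bromo-3-[(tert-butyldimethylsilyl)oxy]phenyl}propanoate | C[C@@H](OC(=O)CCc1ccc(Br)c(O[Si](C)(C)C(C)(C)C)c1)/C=C/c1ccc(O[Si](C)(C)C(C)(C)C)cc1 | intermediate
12 | (E)-O-trimethylsilyl ketene acetal of 11: {[(1E)-3-{4-bromo-3-[(tert-butyldimethylsilyl)oxy]phenyl}-1-{[(2R,3E)-4-{4-[(tert-butyldimethylsilyl)oxy]phenyl}but-3-en-2-yl]oxy}prop-1-en-1-yl]oxy}trimethylsilane | C[Si](C)(C)O/C(O[C@H](C)/C=C/c1ccc(O[Si](C)(C)C(C)(C)C)cc1)=C/Cc1ccc(Br)c(O[Si](C)(C)C(C)(C)C)c1 | intermediate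
13 | trimethylsilyl (2S,3S,4E)-2-({4-bromo-3-[(tert-butyldimethylsilyl)oxy]phenyl}methyl)-3-{4-[(tert-butyldimethylsilyl)oxy]phenyl}hex-4-enoate | C[Si](C)(C)OC(=O)[C@@H](Cc1ccc(Br)c(O[Si](C)(C)C(C)(C)C)c1)[C@H](/C=C/C)c1ccc(O[Si](C)(C)C(C)(C)C)cc1 | intermediate
14 | (2S,3S,4E)-2-({4-bromo-3-[(tert-butyldimethylsilyl)oxy]phenyl}methyl)-3-{4-[(tert-butyldimethylsilyl)oxy]phenyl}hex-4-enoic acid | OC(=O)[C@@H](Cc1ccc(Br)c(O[Si](C)(C)C(C)(C)C)c1)[C@H](/C=C/C)c1ccc(O[Si](C)(C)C(C)(C)C)cc1 | intermediate
15 | methyl (2S,3S,4E)-2-({4-bromo-3-[(tert-butyldimethylsilyl)oxy]phenyl}methyl)-3-{4-[(tert-butyldimethylsilyl)oxy]phenyl}hex-4-enoate | COC(=O)[C@@H](Cc1ccc(Br)c(O[Si](C)(C)C(C)(C)C)c1)[C@H](/C=C/C)c1ccc(O[Si](C)(C)C(C)(C)C)cc1 | intermediate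
16 | methyl (2S,3S)-2-({4-bromo-3-[(tert-butyldimethylsilyl)oxy]phenyl}methyl)-3-{4-[(tert-butyldimethylsilyl)oxy]phenyl}-3-(5-methyl-1,2,4-trioxolan-3-yl)propanoate (secondary ozonide, mixture at the two ring carbons) | COC(=O)[C@@H](Cc1ccc(Br)c(O[Si](C)(C)C(C)(C)C)c1)[C@H](C1OOC(C)O1)c1ccc(O[Si](C)(C)C(C)(C)C)cc1 | intermediate
17 | methyl (2S,3S)-2-({4-bromo-3-[(tert-butyldimethylsilyl)oxy]phenyl}methyl)-3-{4-[(tert-butyldimethylsilyl)oxy]phenyl}-4-oxobutanoate | COC(=O)[C@@H](Cc1ccc(Br)c(O[Si](C)(C)C(C)(C)C)c1)[C@H](C=O)c1ccc(O[Si](C)(C)C(C)(C)C)cc1 | intermediate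
18 | (2S,3S)-3-({4-bromo-3-[(tert-butyldimethylsilyl)oxy]phenyl}methyl)-2-{4-[(tert-butyldimethylsilyl)oxy]phenyl}-4-methoxy-4-oxobutanoic acid | COC(=O)[C@@H](Cc1ccc(Br)c(O[Si](C)(C)C(C)(C)C)c1)[C@H](C(=O)O)c1ccc(O[Si](C)(C)C(C)(C)C)cc1 | intermediate
19 | tributyl(3-methylbut-2-en-1-yl)stannane | CCCC[Sn](CCCC)(CCCC)CC=C(C)C | starting material
20 | (2S,3S)-2-{4-[(tert-butyldimethylsilyl)oxy]phenyl}-3-({3-[(tert-butyldimethylsilyl)oxy]-4-(3-methylbut-2-en-1-yl)phenyl}methyl)-4-methoxy-4-oxobutanoic acid | COC(=O)[C@@H](Cc1ccc(CC=C(C)C)c(O[Si](C)(C)C(C)(C)C)c1)[C@H](C(=O)O)c1ccc(O[Si](C)(C)C(C)(C)C)cc1 | intermediate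
21 | (2S,3S)-2-(4-hydroxyphenyl)-3-{[3-hydroxy-4-(3-methylbut-2-en-1-yl)phenyl]methyl}-4-methoxy-4-oxobutanoic acid | COC(=O)[C@@H](Cc1ccc(CC=C(C)C)c(O)c1)[C@H](C(=O)O)c1ccc(O)cc1 | target

**Step count**
Total steps: 10. Longest linear sequence: 8 (steps 1, 2, 5, 6, 7, 8, 9, 10, from compound 1); steps 3 and 4 form the two-step branch to alcohol 10.

**Steps most likely to fail**

Step 6. Leakage to the Z(O) enolate or partial passage through a boat transition state would erode the anti:syn ratio, and ionisation of the cinnamyl-type ester before rearrangement would erode the chirality transfer. The fallback inverts the geometric pairing with known chemistry and sets out from acid 7. Sonogashira coupling of commercial (S)-but-3-yn-2-ol with tert-butyl(4-iodophenoxy)dimethylsilane (PdCl2(PPh3)2, CuI, Et3N) would give (2S)-4-[4-(TBSO)phenyl]but-3-yn-2-ol F1. Semihydrogenation over Lindlar catalyst (Pd on CaCO3 poisoned with Pb(OAc)2, quinoline, H2) would give (2S,3Z)-4-[4-(TBSO)phenyl]but-3-en-2-ol F2. Steglich esterification of F2 with 7 would give the (Z)-allylic ester F3. Enolisation of F3 with LiN(iPr)2 in THF/DMPU, which favours the Z(O) enolate, and silylation would give the (Z)-silyl ketene acetal F4. In the chair with the aryl group axial and the carbinol methyl equatorial, F4 should rearrange to the same trimethylsilyl ester, so the fallback comes back to the route at 13 and hence 14.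

Step 8. Attack of ozone on the silyloxy-substituted benzene rings, or enolisation of the α-aryl aldehyde before it is oxidised, would cost material or configuration. The fallback sets out from 15 and replaces ozone by osmium-catalysed dihydroxylation with periodate cleavage in one pot (OsO4 2 mol%, NaIO4 4 eq, 2,6-lutidine, dioxane/H2O, rt). The diol methyl (2S,3S)-2-{[4-bromo-3-(TBSO)phenyl]methyl}-3-[4-(TBSO)phenyl]-4,5-dihydroxyhexanoate F5 would be cleaved as it forms, before it can lactonise onto the ester. The fallback comes back to the route at aldehyde 17, which is taken directly into the chlorite oxidation to 18.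

Step 9. Transfer of the allyl group through its γ-terminus (giving the 1,1-dimethylallyl isomer), protodestannylation by the free acid, or protodebromination would lower the return on the most advanced material. The fallback sets out from 18. Coupling with allyltributylstannane (Pd(PPh3)4, iPr2NEt, DMF, 80 °C), where the two allyl termini are equivalent, would give the allyl arene (2S,3S)-3-{[4-(prop-2-en-1-yl)-3-(TBSO)phenyl]methyl}-2-[4-(TBSO)phenyl]-4-methoxy-4-oxobutanoic acid F6. Olefin cross-metathesis of F6 with 2-methylbut-2-ene as cosolvent (second-generation Grubbs catalyst RuCl2(=CHPh)(PCy3)(H2IMes), 5 mol%, CH2Cl2, 40 °C) would convert the allyl into the prenyl group. The fallback comes back to the route at 20.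

**Further compounds**
F1 | step 6 | (2S)-4-{4-[(tert-butyldimethylsilyl)oxy]phenyl}but-3-yn-2-ol | C[C@H](O)C#Cc1ccc(O[Si](C)(C)C(C)(C)C)cc1
F2 | step 6 | (2S,3Z)-4-{4-[(tert-butyldimethylsilyl)oxy]phenyl}but-3-en-2-ol | C[C@H](O)/C=C\c1ccc(O[Si](C)(C)C(C)(C)C)cc1
F3 | step 6 | (2S,3Z)-4-{4-[(tert-butyldimethylsilyl)oxy]phenyl}but-3-en-2-yl 3-{4-bromo-3-[(tert-butyldimethylsilyl)oxy]phenyl}propanoate | C[C@H](OC(=O)CCc1ccc(Br)c(O[Si](C)(C)C(C)(C)C)c1)/C=C\c1ccc(O[Si](C)(C)C(C)(C)C)cc1
F4 | step 6 | (Z)-O-trimethylsilyl ketene acetal of F3: {[(1Z)-3-{4-bromo-3-[(tert-butyldimethylsilyl)oxy]phenyl}-1-{[(2S,3Z)-4-{4-[(tert-butyldimethylsilyl)oxy]phenyl}but-3-en-2-yl]oxy}prop-1-en-1-yl]oxy}trimethylsilane | C[Si](C)(C)O/C(O[C@@H](C)/C=C\c1ccc(O[Si](C)(C)C(C)(C)C)cc1)=C\Cc1ccc(Br)c(O[Si](C)(C)C(C)(C)C)c1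
F5 | step 8 | methyl (2S,3S)-2-({4-bromo-3-[(tert-butyldimethylsilyl)oxy]phenyl}methyl)-3-{4-[(tert-butyldimethylsilyl)oxy]phenyl}-4,5-dihydroxyhexanoate (mixture at C4 and C5) | COC(=O)[C@@H](Cc1ccc(Br)c(O[Si](C)(C)C(C)(C)C)c1)[C@H](C(O)C(C)O)c1ccc(O[Si](C)(C)C(C)(C)C)cc1
F6 | step 9 | (2S,3S)-2-{4-[(tert-butyldimethylsilyl)oxy]phenyl}-3-({3-[(tert-butyldimethylsilyl)oxy]-4-(prop-2-en-1-yl)phenyl}methyl)-4-methoxy-4-oxobutanoic acid | COC(=O)[C@@H](Cc1ccc(CC=C)c(O[Si](C)(C)C(C)(C)C)c1)[C@H](C(=O)O)c1ccc(O[Si](C)(C)C(C)(C)C)cc1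
A1 | direct plan | 3-[3-hydroxy-4-(3-methylbut-2-en-1-yl)phenyl]-2-oxopropanoic acid | OC(=O)C(=O)Cc1ccc(CC=C(C)C)c(O)c1
A2 | direct plan | 4-[4-{[3-acetoxy-4-(3-methylbut-2-en-1-yl)phenyl]methyl}-2,5-dioxo-2,5-dihydrofuran-3-yl]phenyl acetate | CC(=O)Oc1ccc(cc1)C1=C(Cc2ccc(CC=C(C)C)c(OC(C)=O)c2)C(=O)OC1=O
A3 | direct plan | 4-[(3S,4S)-4-{[3-acetoxy-4-(3-methylbut-2-en-1-yl)phenyl]methyl}-2,5-dioxooxolan-3-yl]phenyl acetate (cis) | O=C1[C@@H](Cc2ccc(CC=C(C)C)c(OC(C)=O)c2)[C@H](C(=O)O1)c3ccc(OC(C)=O)cc3
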